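I counted lifetimes.

the same everywhere: free catalyst 12 mol%
- north-west: solid substrate 40 mM; reagent 7 equiv; run made earlier
- east: solid substrate 40 mM; reagent 11 equiv; run made earlier
- south: solid substrate 20 mM; reagent 5 equiv; run made earlier
- flask: solid substrate 40 mM; reagent 5.00 equiv; time 1.0 h

| run | time / min | solid substrate / % | target / % |
|---|---|---|---|
| north-west | 8.00 | 95.6 | 0.2 |
| north-west | 15.0 | 91.9 | 2.0 |
| north-west | 25.0 | 88.0 | 3.3 |
| north-west | 30.0 | 86.8 | 5.0 |
| north-west | 40.0 | 82.9 | 7.9 |
| north-west | 50.0 | 80.4 | 10.2 |
| north-west | 60.0 | 77.5 | 12.9 |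
| east | 3.00 | 97.9 | 0 |
| east | 10.0 | 94.3 | 1.4 |
| east | 15.0 | 92.0 | 1.9 |
| east | 25.0 | 87.8 | 3.7 |
| east | 40.0 | 84.2 | 7.1 |
| east | 50.0 | 80.2 | 10.7 |
| east | 60.0 | 77.4 | 13.2 |
| south | 5.00 | 93.7 | 0 |
| south | 15.0 | 84.5 | 1.7 |
| south | 30.0 | 75.2 | 5.5 |
| south | 40.0 | 70.5 | 8.6 |
| south | 60.0 | 62.8 | 15.2 |

(scatter of a reading: 0.3 percentage points)

- at the start none of the solid substrate is in solution
- what has only dissolved of solid substrate counts as not reacted
- the earlier runs do not show how much of reagent is bound; that part of a forecast is a guess

- part of the solid substrate that has reacted (what has only dissolved counts as not reacted) at 1.0 h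
- share of the unused reagent that is free and not bound as idle adduct, at 1.0 h

The north-west and east runs ended at 12.9% and 13.2% target, so I pooled them to stand for this flask, which has the same solid charge and catalyst loading. At their middle reading the dissolved fraction of the charge, neither solid nor target, averaged 9.25%, and target gained 5.55% of the charge in 20.0 min. Dividing that fraction by the gain per minute gave 33.3 min, the pseudo-first-order lifetime of dissolved substrate.

The ladder then read as follows. Extrapolated back, target began after a lag of 13.0 min, shorter than the lifetime. The lifetime was shorter than the asked time, and at that pace the remaining solid needed 4.65 h, longer than the asked time. So I expected this flask to hold a steady dissolved fraction feeding target, and I reckoned 13.1% reacted.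

The forecast, holding that “dissolution limits supply”, gave 13% (12.3% to 13.8%) and 97.7% free (97.2% to 99.8%).

The flask ran by this scheme:

    reagent + free catalyst ⇌ catalyst intermediate A (K = 4.77 M⁻¹, k = 957 M⁻¹ min⁻¹)
    catalyst intermediate A ⇌ released group + catalyst intermediate B (K = 0.598 M, k = 16.9 min⁻¹)
    catalyst intermediate B ⇌ catalyst intermediate C (K = 0.532, k = 2.50 min⁻¹)
    starting material + catalyst intermediate C ⇌ catalyst intermediate D (K = 48.3 M⁻¹, k = 32.9 M⁻¹ min⁻¹)
    catalyst intermediate D → free catalyst + target (k = 1.03 min⁻¹)
    reagent + released group ⇌ idle adduct, settled at all times (K = 14.0 M⁻¹)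
    solid substrate ⇌ starting material, rate k7*(cs7 - [starting material]) while solid is left; crystals form when [starting material] > cs7 (solubility = 6.30 mM, k = 0.0428 min⁻¹)
    crystals ⇌ released group, rate k8*(cs8 - [released group]) while solid is left; crystals form when [released group] > cs8 (solubility = 4.30 mM, k = 0.527 min⁻¹)

This flask gave 13.5% reacted and 96.2% free. The same division on it, with starting material averaged between 0.500 h and 1.0 h, gave a lifetime of 31.1 min, beside the 33.3 min I had read from the runs. For the neighbouring flask at 4.8 mol% catalyst, I stretched this flask's 31.1 min inversely with loading to 77.6 min. With that flask's 11.7% starting material at 1.00 h and the same lag, this reckons 7.09% target, more than the 6.46% that neighbouring flask held at 1.00 h.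

(The readings were computed with constants of no real substance; noise was put on by code.)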